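**Retrosynthetic overview** (octahydroazulene numbering: C3 = CH–iPr, C3a = C–OH, C6 = C–CH3, C7 = CH=, C8 = CH–O, C8a = C–CH3)
1. Last operations: anisoylation of the C8 hydroxyl and isopropyl ⇐ isopropenyl.
2. Enabling feature: C3a–OH and C3–isopropenyl sit cis on adjacent cyclopentane carbons (a homoallylic alcohol, the carbonyl-ene retron for bond C3–C3a); the C3a ketone so revealed is γ,δ to the C6=C7 alkene of the seven-membered ring (a cyclohept-4-enone, the Claisen retron for bond C4–C5).
3. Both carbocycles therefore come in one flask from a monocyclic 2-methylidene-5-isopropenyloxolane: seven-membered ring first by [3,3] ring expansion, five-membered ring last by ene closure. The oxolane ring is not in the target, is cleaved on the way, and its C5 epimers converge.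
4. The oxolane comes from a γ-lactone by methylenation, the lactone from a 3,3-dialkylated dimethyl (R)-malate: malate C2 becomes C8, the quaternary C8a is set by two successive Fráter–Seebach alkylations (chain, then methyl), and C6/C7 arrive as isopropenylmagnesium bromide.
5. Ring order: lactone/oxolane (temporary) → cycloheptene → cyclopentane.

Key step: step 8

Remark: the SMILES is read as the all-cis isomer (C8–O, C8a–CH3, C3a–OH and C3–isopropyl on one face of a cis-fused bicycle), 3R,3aS,8S,8aR; compounds 1, 3, 15 and the named reagents are taken as commercial.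

Step 1
Reactants: 1 5-bromo-2-methylpent-2-ene
Product: 2 5-iodo-2-methylpent-2-ene
Conditions: NaI, acetone, reflux
Reagents that add atoms: sodium iodide, [Na+].[I-]
Why: Finkelstein halide exchange (SN2), driven by precipitation of NaBr, should give the more reactive homoallylic iodide needed for the enolate alkylation.

Step 2
Reactants: 3 dimethyl (R)-malate; 2 5-iodo-2-methylpent-2-ene
Product: 4 dimethyl (2R,3S)-2-hydroxy-3-(4-methylpent-3-en-1-yl)butanedioate
Conditions: LiHMDS (2.2 equiv), THF, −78 → −20 °C; then 2, DMPU, −78 → 0 °C; aq. work-up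
Reagents that add atoms: none
Why: Fráter–Seebach alkylation: the chelated lithium alkoxide–enolate of the β-hydroxy ester should be alkylated at C3 on the face anti to the C1 ester arm (2R,3S expected as the major isomer), and this configuration is only provisional because C3 is re-enolised in step 3.

Step 3
Reactants: 4 dimethyl (2R,3S)-2-hydroxy-3-(4-methylpent-3-en-1-yl)butanedioate
Product: 5 dimethyl (2R,3R)-2-hydroxy-3-methyl-3-(4-methylpent-3-en-1-yl)butanedioate
Conditions: LDA (2.3 equiv), THF, −78 → −20 °C; MeI, −78 → −10 °C; aq. work-up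
Reagents that add atoms: iodomethane, CI
Why: Second Fráter–Seebach alkylation: the fully substituted alkoxide–enolate should again take the electrophile on the face anti to the C1 ester arm, so that methyl ends up erythro to the hydroxyl and the chain threo, which sets the quaternary centre as 3R (the future C8a, with CH3 cis to the C8 oxygen) under control of the malate stereocentre.

Step 4
Reactants: 5 dimethyl (2R,3R)-2-hydroxy-3-methyl-3-(4-methylpent-3-en-1-yl)butanedioate
Product: 6 dimethyl (2R,3R)-2-[(tert-butyldimethylsilyl)oxy]-3-methyl-3-(4-methylpent-3-en-1-yl)butanedioate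
Conditions: TBSOTf, 2,6-lutidine, CH2Cl2, 0 °C → rt
Reagents that add atoms: tert-butyldimethylsilyl trifluoromethanesulfonate, CC(C)(C)[Si](C)(C)OS(=O)(=O)C(F)(F)F
Why: Silylation of the hindered secondary alcohol with the silyl triflate gives a protecting group that should survive hydride, Grignard reagent, titanium methylidene, 170 °C and Me2AlCl.

Step 5
Reactants: 6 dimethyl (2R,3R)-2-[(tert-butyldimethylsilyl)oxy]-3-methyl-3-(4-methylpent-3-en-1-yl)butanedioate
Product: 7 methyl (2R,3R)-3-[(tert-butyldimethylsilyl)oxy]-2-methyl-2-(4-methylpent-3-en-1-yl)-4-oxobutanoate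
Conditions: DIBAL-H (1.1 equiv), CH2Cl2, −78 °C; MeOH, aq. Rochelle salt
Reagents that add atoms: none
Why: DIBAL-H half-reduction: the α-silyloxy ester should be reduced selectively through a tetrahedral aluminate that is stable at −78 °C, whereas the ester on the quaternary carbon is more hindered and not activated.

Step 6
Reactants: 7 methyl (2R,3R)-3-[(tert-butyldimethylsilyl)oxy]-2-methyl-2-(4-methylpent-3-en-1-yl)-4-oxobutanoate
Product: 9 (3R,4R,5RS)-4-[(tert-butyldimethylsilyl)oxy]-3-methyl-3-(4-methylpent-3-en-1-yl)-5-(prop-1-en-2-yl)oxolan-2-one, via open-chain hydroxy ester 8 (not isolated)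
Conditions: CH2=C(CH3)MgBr (1.2 equiv), THF, −78 °C → rt; aq. work-up
Reagents that add atoms: isopropenylmagnesium bromide, CC(=C)[Mg]Br
Why: Grignard 1,2-addition to the aldehyde followed by acyl substitution of the neighbouring methyl ester by the new alkoxide (5-exo-trig lactonisation, favoured by the gem-dialkyl effect) should give the γ-lactone; the new carbinol centre is left uncontrolled on purpose because it becomes sp2 in step 8.

Step 7
Reactants: 9 (3R,4R,5RS)-4-[(tert-butyldimethylsilyl)oxy]-3-methyl-3-(4-methylpent-3-en-1-yl)-5-(prop-1-en-2-yl)oxolan-2-one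
Product: 10 (3R,4R,5RS)-4-[(tert-butyldimethylsilyl)oxy]-3-methyl-2-methylidene-3-(4-methylpent-3-en-1-yl)-5-(prop-1-en-2-yl)oxolane
Conditions: Cp2TiMe2 (2.5 equiv), PhMe, 70 °C, dark; filtration through basic alumina
Reagents that add atoms: dimethyltitanocene, C[Ti](C)(C1C=CC=C1)C1C=CC=C1
Why: Petasis methylenation: the titanium methylidene formed on heating should convert the lactone carbonyl into the exocyclic enol ether by [2+2] addition and cycloreversion, and the double bond cannot migrate into the ring because C3 is quaternary.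

Step 8
Reactants: 10 (3R,4R,5RS)-4-[(tert-butyldimethylsilyl)oxy]-3-methyl-2-methylidene-3-(4-methylpent-3-en-1-yl)-5-(prop-1-en-2-yl)oxolane
Product: 12 (3R,3aS,8S,8aR)-8-[(tert-butyldimethylsilyl)oxy]-6,8a-dimethyl-3-(prop-1-en-2-yl)-2,3,4,5,8,8a-hexahydroazulen-3a(1H)-ol, via cycloheptenone 11 (not isolated)
Conditions: PhMe, 170 °C (sealed, base-washed tube); then −78 °C, CH2Cl2, Me2AlCl (2.2 equiv), → 0 °C; aq. Rochelle salt
Reagents that add atoms: none
Why: Heating induces a Claisen ([3,3]-sigmatropic) ring expansion of the 2-methylidene-5-alkenyloxolane, in which the exocyclic CH2 bonds to the isopropenyl CH2 through a boat-like array while the allylic C5–O bond breaks, so that cyclohept-4-enone 11 forms and both C5 epimers of 10 converge because C5 becomes the sp2 carbon C7; Me2AlCl then binds the new ketone and the trisubstituted alkene of the side chain adds to it in a type I intramolecular carbonyl-ene reaction (C3–C3a bond, allylic hydrogen to oxygen, the O–H quenched by Al–CH3 as methane). The closest known reaction types are the thermal ring enlargement of lactone-derived 2-methylidene-5-vinyl cyclic ethers to cycloalk-4-enones and the Me2AlCl-promoted ene cyclisation of olefinic ketones to cis-2-isopropenyl cycloalkanols. The seven-membered ring closes by sigmatropic ring enlargement (C4–C5 bond made, ring C–O bond broken, only the ring-cis C6=C7 geometry possible) and the five-membered ring by 5-exo attack of the alkene on the carbonyl carbon inside a six-centre ene transition state. C3a is controlled by C8a and C8: the three-carbon tether delivers the alkene to the carbonyl face on the side of its own attachment, and the OTBS group at C8, trans to the chain and pseudo-axial, covers the other face, so that the bicycle is cis-fused with OH cis to the C8a methyl and to the C8 oxygen. C3 is controlled by the closed ene transition state, which holds the carbonyl oxygen and the forming isopropenyl group syn and so gives the cis C3a–OH/C3–isopropenyl pair. The step needs the concerted ene closure to outrun methyl transfer from aluminium, Prins-type chloride capture and ionisation of the allylic silyl ether, which is secured by the quaternary C8a (no enolisation or β-elimination), the short tether to a nucleophilic trisubstituted alkene and a proton-scavenging Lewis acid at low temperature.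

Step 9
Reactants: 12 (3R,3aS,8S,8aR)-8-[(tert-butyldimethylsilyl)oxy]-6,8a-dimethyl-3-(prop-1-en-2-yl)-2,3,4,5,8,8a-hexahydroazulen-3a(1H)-ol
Product: 13 (3R,3aS,8S,8aR)-8-[(tert-butyldimethylsilyl)oxy]-6,8a-dimethyl-3-(propan-2-yl)-2,3,4,5,8,8a-hexahydroazulen-3a(1H)-ol
Conditions: H2 (1 atm), RhCl(PPh3)3 (10 mol %), PhH–EtOH, rt
Reagents that add atoms: none
Why: Hydrogenation with Wilkinson's catalyst should saturate the unhindered 1,1-disubstituted isopropenyl group and leave the trisubstituted ring alkene untouched; no stereocentre is formed.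

Step 10
Reactants: 13 (3R,3aS,8S,8aR)-8-[(tert-butyldimethylsilyl)oxy]-6,8a-dimethyl-3-(propan-2-yl)-2,3,4,5,8,8a-hexahydroazulen-3a(1H)-ol
Product: 14 (3R,3aS,8S,8aR)-6,8a-dimethyl-3-(propan-2-yl)-2,3,4,5,8,8a-hexahydroazulene-3a,8(1H)-diol
Conditions: TBAF, THF, rt → 40 °C; aq. work-up
Reagents that add atoms: none
Why: Fluoride-induced desilylation, driven by the Si–F bond, should free the C8 hydroxyl without touching the tertiary alcohol or the alkene.

Step 11
Reactants: 14 (3R,3aS,8S,8aR)-6,8a-dimethyl-3-(propan-2-yl)-2,3,4,5,8,8a-hexahydroazulene-3a,8(1H)-diol; 15 4-methoxybenzoyl chloride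
Product: 16 (3R,3aS,8S,8aR)-3a-hydroxy-6,8a-dimethyl-3-(propan-2-yl)-1,2,3,3a,4,5,8,8a-octahydroazulen-8-yl 4-methoxybenzoate
Conditions: Et3N, DMAP, CH2Cl2, 0 °C → rt
Reagents that add atoms: none
Why: DMAP-catalysed acylation (nucleophilic catalysis via the acylpyridinium ion) should esterify the secondary allylic hydroxyl selectively, the tertiary ring-fusion hydroxyl being too hindered, with retention at C8.

**Compound list**
1 | 5-bromo-2-methylpent-2-ene | CC(C)=CCCBr | starting material
2 | 5-iodo-2-methylpent-2-ene | CC(C)=CCCI | intermediate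
3 | dimethyl (R)-malate | COC(=O)C[C@@H](O)C(=O)OC | starting material
4 | dimethyl (2R,3S)-2-hydroxy-3-(4-methylpent-3-en-1-yl)butanedioate | CC(C)=CCC[C@@H]([C@@H](O)C(=O)OC)C(=O)OC | intermediate
5 | dimethyl (2R,3R)-2-hydroxy-3-methyl-3-(4-methylpent-3-en-1-yl)butanedioate | CC(C)=CCC[C@]([C@@H](O)C(=O)OC)(C(=O)OC)C | intermediate
6 | dimethyl (2R,3R)-2-[(tert-butyldimethylsilyl)oxy]-3-methyl-3-(4-methylpent-3-en-1-yl)butanedioate | CC(C)=CCC[C@]([C@@H](O[Si](C)(C)C(C)(C)C)C(=O)OC)(C(=O)OC)C | intermediate
7 | methyl (2R,3R)-3-[(tert-butyldimethylsilyl)oxy]-2-methyl-2-(4-methylpent-3-en-1-yl)-4-oxobutanoate | CC(C)=CCC[C@]([C@@H](O[Si](C)(C)C(C)(C)C)C=O)(C(=O)OC)C | intermediate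
8 | methyl (2R,3R,4RS)-3-[(tert-butyldimethylsilyl)oxy]-4-hydroxy-2,5-dimethyl-2-(4-methylpent-3-en-1-yl)hex-5-enoate (not isolated) | CC(C)=CCC[C@]([C@@H](O[Si](C)(C)C(C)(C)C)C(O)C(C)=C)(C(=O)OC)C | intermediate
9 | (3R,4R,5RS)-4-[(tert-butyldimethylsilyl)oxy]-3-methyl-3-(4-methylpent-3-en-1-yl)-5-(prop-1-en-2-yl)oxolan-2-one | CC(C)=CCC[C@@]1(C)C(=O)OC(C(C)=C)[C@@H]1O[Si](C)(C)C(C)(C)C | intermediate
10 | (3R,4R,5RS)-4-[(tert-butyldimethylsilyl)oxy]-3-methyl-2-methylidene-3-(4-methylpent-3-en-1-yl)-5-(prop-1-en-2-yl)oxolane | CC(C)=CCC[C@@]1(C)C(=C)OC(C(C)=C)[C@@H]1O[Si](C)(C)C(C)(C)C | intermediate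
11 | (2R,3S)-3-[(tert-butyldimethylsilyl)oxy]-2,5-dimethyl-2-(4-methylpent-3-en-1-yl)cyclohept-4-en-1-one (not isolated) | CC(C)=CCC[C@@]1(C)C(=O)CCC(C)=C[C@@H]1O[Si](C)(C)C(C)(C)C | intermediate
12 | (3R,3aS,8S,8aR)-8-[(tert-butyldimethylsilyl)oxy]-6,8a-dimethyl-3-(prop-1-en-2-yl)-2,3,4,5,8,8a-hexahydroazulen-3a(1H)-ol | CC(C)(C)[Si](C)(C)O[C@H]1C=C(C)CC[C@]2(O)[C@@H](C(C)=C)CC[C@]12C | intermediate
13 | (3R,3aS,8S,8aR)-8-[(tert-butyldimethylsilyl)oxy]-6,8a-dimethyl-3-(propan-2-yl)-2,3,4,5,8,8a-hexahydroazulen-3a(1H)-ol | CC(C)(C)[Si](C)(C)O[C@H]1C=C(C)CC[C@]2(O)[C@@H](C(C)C)CC[C@]12C | intermediate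
14 | (3R,3aS,8S,8aR)-6,8a-dimethyl-3-(propan-2-yl)-2,3,4,5,8,8a-hexahydroazulene-3a,8(1H)-diol | O[C@H]1C=C(C)CC[C@]2(O)[C@@H](C(C)C)CC[C@]12C | intermediate
15 | 4-methoxybenzoyl chloride | COc1ccc(C(=O)Cl)cc1 | starting material
16 | (3R,3aS,8S,8aR)-3a-hydroxy-6,8a-dimethyl-3-(propan-2-yl)-1,2,3,3a,4,5,8,8a-octahydroazulen-8-yl 4-methoxybenzoate | COc1ccc(C(=O)O[C@H]2C=C(C)CC[C@]3(O)[C@@H](C(C)C)CC[C@]23C)cc1 | target

**Step count and risks**
Total steps: 11. Longest linear sequence: 11 steps (1 → 16); 10 steps from dimethyl (R)-malate.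

Steps most likely to fail:

Step 8. The ene stage may leave the concerted path (stepwise Prins closure with chloride capture or proton loss to a tetrasubstituted alkene, ionisation of the allylic silyl ether) or close with poor control of the ring fusion. Fallback: setting out from 10, only the thermal ring expansion would be run and cycloheptenone 11 isolated. HF·pyridine would then free the hydroxyl to give (2R,3S)-3-hydroxy-2,5-dimethyl-2-(4-methylpent-3-en-1-yl)cyclohept-4-en-1-one F1. With Me2AlCl (3 equiv) this hydroxyl would become an aluminium alkoxide that chelates and activates the ketone from its own face, so that the chain has to add from the opposite face in a hydroxyl-directed ene closure to (3R,3aS,8S,8aR)-6,8a-dimethyl-3-(prop-1-en-2-yl)-2,3,4,5,8,8a-hexahydroazulene-3a,8(1H)-diol F2. Hydrogenation under the conditions of step 9 would return to the route at 14.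

Step 7. The titanium methylidene may fail to add to the lactone carbonyl next to the quaternary carbon, or the enol ether may be hydrolysed during isolation. Fallback: setting out from 9, addition of MeLi (THF, −78 °C) to the lactone carbonyl would give the hemiketal (2RS,3R,4R,5RS)-4-[(tert-butyldimethylsilyl)oxy]-2,3-dimethyl-3-(4-methylpent-3-en-1-yl)-5-(prop-1-en-2-yl)oxolan-2-ol F3. Dehydration with (CF3CO)2O/pyridine, which can only go towards the methyl group because C3 is quaternary, would return to the route at 10.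

Step 2. Slow SN2 reaction of the non-activated iodide and E2 loss of HI from it may consume the dianion. Fallback: setting out from 3, the same dianion would be alkylated with allyl bromide to give dimethyl (2R,3S)-2-hydroxy-3-(prop-2-en-1-yl)butanedioate F4. Methylation as in step 3 would give dimethyl (2R,3R)-2-hydroxy-3-methyl-3-(prop-2-en-1-yl)butanedioate F5, and silylation as in step 4 would give dimethyl (2R,3R)-2-[(tert-butyldimethylsilyl)oxy]-3-methyl-3-(prop-2-en-1-yl)butanedioate F6. Hydroboration with 9-BBN and oxidative work-up (NaBO3) would give dimethyl (2R,3R)-2-[(tert-butyldimethylsilyl)oxy]-3-(3-hydroxypropyl)-3-methylbutanedioate F7, and Dess–Martin oxidation would give dimethyl (2R,3R)-2-[(tert-butyldimethylsilyl)oxy]-3-methyl-3-(3-oxopropyl)butanedioate F8. Wittig olefination with isopropylidenetriphenylphosphorane would return to the route at 6.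

**Further compounds**
F1 | step 8 | (2R,3S)-3-hydroxy-2,5-dimethyl-2-(4-methylpent-3-en-1-yl)cyclohept-4-en-1-one | CC(C)=CCC[C@@]1(C)C(=O)CCC(C)=C[C@@H]1O
F2 | step 8 | (3R,3aS,8S,8aR)-6,8a-dimethyl-3-(prop-1-en-2-yl)-2,3,4,5,8,8a-hexahydroazulene-3a,8(1H)-diol | O[C@H]1C=C(C)CC[C@]2(O)[C@@H](C(C)=C)CC[C@]12C
F3 | step 7 | (2RS,3R,4R,5RS)-4-[(tert-butyldimethylsilyl)oxy]-2,3-dimethyl-3-(4-methylpent-3-en-1-yl)-5-(prop-1-en-2-yl)oxolan-2-ol | CC(C)=CCC[C@@]1(C)C(C)(O)OC(C(C)=C)[C@@H]1O[Si](C)(C)C(C)(C)C
F4 | step 2 | dimethyl (2R,3S)-2-hydroxy-3-(prop-2-en-1-yl)butanedioate | C=CC[C@@H]([C@@H](O)C(=O)OC)C(=O)OC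
F5 | step 2 | dimethyl (2R,3R)-2-hydroxy-3-methyl-3-(prop-2-en-1-yl)butanedioate | C=CC[C@]([C@@H](O)C(=O)OC)(C(=O)OC)C
F6 | step 2 | dimethyl (2R,3R)-2-[(tert-butyldimethylsilyl)oxy]-3-methyl-3-(prop-2-en-1-yl)butanedioate | C=CC[C@]([C@@H](O[Si](C)(C)C(C)(C)C)C(=O)OC)(C(=O)OC)C
F7 | step 2 | dimethyl (2R,3R)-2-[(tert-butyldimethylsilyl)oxy]-3-(3-hydroxypropyl)-3-methylbutanedioate | OCCC[C@]([C@@H](O[Si](C)(C)C(C)(C)C)C(=O)OC)(C(=O)OC)C
F8 | step 2 | dimethyl (2R,3R)-2-[(tert-butyldimethylsilyl)oxy]-3-methyl-3-(3-oxopropyl)butanedioate | O=CCC[C@]([C@@H](O[Si](C)(C)C(C)(C)C)C(=O)OC)(C(=O)OC)C
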